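- In the dawn run, Q reads 7.7 % at 30.0 s and 7.6 % at 90.0 s, while J climbs from 25.4 % to 41.7 %.

| flask | Z | E | D | remark | time |
|---|---|---|---|---|---|
| dawn | 0.020 M | 1.3 equiv | 5 equiv | run made earlier |  |
| spring | 0.020 M | 1.3 equiv | 2.5 equiv | run made earlier |  |
| autumn | 0.020 M | 1.3 equiv | 10 equiv | run made earlier |  |
| south | 0.020 M | 1.30 equiv (fed, over 30 s) | 5.00 equiv | all else is in the flask from the start; the feed brings no volume worth counting | 2.5 min |
| north-west | 0.020 M | 1.30 equiv | 5.00 equiv | everything together at the start | 2.5 min |
| north-east | 0.020 M (fed, over 30 s) | 1.30 equiv | 5.00 equiv | all else is in the flask from the start; the feed brings no volume worth counting | 2.5 min |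
| south-west | 0.020 M | 1.30 equiv (fed, over 8.0 s) | 5.00 equiv | all else is in the flask from the start; the feed brings no volume worth counting | 2.5 min |

- dawn (time / s: Q / %, J / %): 10.0: 5.1, 8.8; 20.0: 6.7, 20.0; 30.0: 7.7, 25.4; 50.0: 7.5, 34.3; 60.0: 7.7, 35.6; 90.0: 7.6, 41.7
- spring (time / s: Q / %, J / %): 15.0: 6.9, 13.7; 30.0: 8.7, 25.0; 50.0: 7.9, 35.0; 60.0: 8.1, 37.3; 80.0: 6.5, 41.5; 90.0: 9.5, 43.4
- autumn (time / s: Q / %, J / %): 15.0: 5.7, 14.9; 30.0: 6.9, 26.6; 50.0: 8.7, 33.4; 60.0: 9.0, 36.5; 80.0: 8.1, 39.5; 90.0: 8.2, 43.2

(scatter of a reading: 1 percentage point)

- percentages count the Z that a species holds: one J counts as two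

* the flask that comes out highest in share of Q in Q plus J, or "all alike" when all lie within 1.5 percentage points (south / north-west / north-east / south-west / all alike)
* share of Q in Q plus J at the end, south
* share of Q in Q plus J at the end, north-west
* share of Q in Q plus J at the end, north-east
* share of Q in Q plus J at the end, south-west

- A bench rule says a product stops when its reagent is used up, which would make E the limiting reagent for Q. So do the sum for E, in fractions of the Z charge.
- Credit the products generously: two E per Z held in Q, one per Z held in J. Divide that by the E charged, and you have the E count43.8 %, the most of the charged E that the products can hold. A count of one is the zero of the scale: on this generous credit, the products could then hold the charged E. Because the credit is a ceiling, a count of one would not show that no E went elsewhere, but a count below one does show a shortfall: E that is in neither Q nor J.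
- In the dawn run the count reads 31.4 % at 30.0 s, when the Q readings stop climbing, and 43.8 % at 90.0 s.
- That is the border of the bench rule. The last dawn reading puts at least 56.2 % of the E in neither Q nor J.
- My own assumption is that this hidden loss needs E to meet E. Then thin E should raise the count, so I rank south first. North-east should come last, since its E stands with no Z at the start.
- The dawn share of Q is 15.4 %, read from the last reading. That makes share per count 0.352, and I expect the share to follow the count.
- The forecast runs the other way, choosing north-east with 35 % there, 14 % for north-west, 11 % for south-west and 6 % for south, on the ground that “Feeding Z keeps I low against plentiful E, which favours Q over dimerisation”.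
- The highest flask is south, at 20.4 %, with south-west at 18.2 %, north-west at 15.8 % and north-east at 9.34 %.

    Z + E → D + G (k = 2.20 M⁻¹ s⁻¹)
    G + E → D + Q (k = 5.90 M⁻¹ s⁻¹)
    Z + G → J (k = 3.20 M⁻¹ s⁻¹)
    2 E → X (k = 5.60 M⁻¹ s⁻¹)

- At 2.50 min, south still holds Z at 32.4 %, while E stands at 0.47 % of its charge and X at 0.00746 M. The E count of south is 61.2 %, higher than the dawn count of 43.8 %. Multiplied by the dawn ratio of 0.352, it gives 21.5 %. The count of north-east is 25.3 %, and the same ratio gives 8.91 %, where north-east stands at 9.34 %.

All runs stem from a simulated flask with constants of no real substance; the scatter is artificial.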